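The target is cut at the aryl–C4 and O1–C2 bonds of the chromene and, in the terpenoid half, across the cyclohexene ring at C1′–C6′ and C2′–C3′. The cis pair of methyl groups on quaternary C1′ and on C2′ of this ring is the E geometry of tiglaldehyde in disguise. One enantioselective Diels–Alder reaction between that enal and a Z-configured 3-silyloxypenta-1,3-diene therefore closes the ring, forms both bonds and fixes C1′ and C2′, with the formyl carbon becoming chain carbon Cα. The ketone oxygen is then traded for the C3′=C4′ alkene, and the chromene stereocentre C2 comes from a Sharpless epoxide opened with inversion by a symmetric resorcinol.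

Key step: step 2

Remarks on the chemistry:
- Chromene atoms are O1, C2–C8a; cyclohexene atoms are C1′–C6′; the chain carbons are Cα (on C1′) and Cβ (on C2).
- C3′ is an epimer mixture until the enol triflate erases it.
- The acetal carbons of the tetrahydropyranyl ethers are unassigned mixtures.
- The tartrate enantiomer is assigned from the usual face-selection rule of the titanium–tartrate epoxidation.
- The sense of the cycloaddition catalyst is assigned from the accepted formyl-binding model and would be confirmed by correlation on the first batch.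

Step 1
Reactants: 1 pent-1-en-3-one
Product: 2 (Z)-3-(triisopropylsilyloxy)penta-1,3-diene
Conditions: TIPSOTf, Et3N, CH2Cl2, 0 °C → rt
Reagents that add atoms: triisopropylsilyl trifluoromethanesulfonate, CC(C)[Si](C(C)C)(C(C)C)OS(=O)(=O)C(F)(F)F
Why: Soft enolisation (silyl enol ether formation), in which the silyl triflate activates the carbonyl oxygen and Et3N removes a proton from the ethyl CH2, gives the cross-conjugated 2-silyloxydiene with the Z enol ether geometry that this method normally delivers from ethyl ketones.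

Step 2
Reactants: 2 (Z)-3-(triisopropylsilyloxy)penta-1,3-diene; 3 (E)-2-methylbut-2-enal
Product: 4 (1R,2R)-1,2,3-trimethyl-4-(triisopropylsilyloxy)cyclohex-4-ene-1-carbaldehyde (C3 epimers)
Conditions: (S)-3,3-diphenyl-1-(o-tolyl)tetrahydro-1H,3H-pyrrolo[1,2-c][1,3,2]oxazaborole (20 mol%), HNTf2 (16 mol%), 2 (2.5 equiv), CH2Cl2, −40 → −20 °C
Reagents that add atoms: none
Why: The N-protonated oxazaborolidine binds the formyl oxygen of 3 anti to the alkenyl group, with the formyl C–H held near the ring oxygen, which lowers the LUMO of the s-trans enal and lets an aryl group of the catalyst cover one face, so the diene adds to the open face in a concerted, asynchronous [4+2] cycloaddition. The closest known reaction type is the cationic-oxazaborolidine-catalysed Diels–Alder reaction of 2-silyloxydienes with α-substituted enals. The cyclohexene ring closes by intermolecular [4+2] annulation, bonds C2′–C3′ (leading) and C1′–C6′ forming suprafacially on both partners. C1′ is set by the catalyst-controlled enantioface of the enal (the S catalyst is expected to give 1R), C2′ follows from the E geometry of 3 because suprafacial addition keeps the two methyl groups cis whatever the endo or exo mode, and C3′ is left uncontrolled because step 4 removes it. The step needs para regiochemistry, secured by the silyloxy group, which makes the methyl-bearing diene terminus the nucleophilic end that attacks the enal β-carbon, and it needs the Z diene so that the terminal methyl points outward in the s-cis conformer. The bulky, acid-robust triisopropylsilyl ether is chosen because forming C2′–C3′ between two methyl-bearing carbons is slow and demands long exposure to a strong Lewis acid.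

Step 3
Reactants: 4 (1R,2R)-1,2,3-trimethyl-4-(triisopropylsilyloxy)cyclohex-4-ene-1-carbaldehyde
Product: 6 (3R,4S)-4-ethenyl-2,3,4-trimethylcyclohexan-1-one (C2 epimers), via vinyl silyl enol ether 5 (not isolated)
Conditions: Ph3PCH3Br, KOtBu, THF, 0 °C → rt; then 3 M HCl, rt
Reagents that add atoms: methyltriphenylphosphonium bromide (CH2 donor as its ylide), C[P+](c1ccccc1)(c1ccccc1)c1ccccc1.[Br-]
Why: Wittig methylenation of the non-enolisable aldehyde adds Cβ, and acid hydrolysis of the silyl enol ether by C-protonation then unveils the C4′ ketone, leaving C1′ and C2′ untouched and C3′ as an inconsequential epimer mixture.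

Step 4
Reactants: 6 (3R,4S)-4-ethenyl-2,3,4-trimethylcyclohexan-1-one
Product: 7 (3S,4S)-4-ethenyl-2,3,4-trimethylcyclohex-1-en-1-yl trifluoromethanesulfonate
Conditions: Tf2O, 2,6-di-tert-butyl-4-methylpyridine, CH2Cl2, 0 °C → rt
Reagents that add atoms: trifluoromethanesulfonic anhydride, O=S(=O)(OS(=O)(=O)C(F)(F)F)C(F)(F)F
Why: Enol triflate formation under thermodynamic control, by O-triflylation of the ketone and proton loss to the hindered pyridine, should favour the more substituted C3′=C4′ enol triflate, which also erases the C3′ stereocentre so that both epimers converge.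

Step 5
Reactants: 7 (3S,4S)-4-ethenyl-2,3,4-trimethylcyclohex-1-en-1-yl trifluoromethanesulfonate
Product: 8 (5S,6R)-5-ethenyl-1,5,6-trimethylcyclohex-1-ene
Conditions: Pd(OAc)2 (5 mol%), PPh3, HCO2H, n-Bu3N, DMF, 60 °C; volatile product kept as a concentrated solution
Reagents that add atoms: none
Why: Palladium-catalysed formate reduction of an enol triflate (oxidative addition, formate exchange, decarboxylation, C–H reductive elimination) replaces OTf by H without moving the double bond, and the vinyl group on a quaternary carbon cannot isomerise.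

Step 6
Reactants: 9 but-2-yn-1-ol
Product: 11 (Z)-3-iodobut-2-en-1-ol, via cyclic vinylalanate 10 (not isolated)
Conditions: NaAlH2(OCH2CH2OCH3)2, THF, 0 °C → rt; then I2, −78 °C
Reagents that add atoms: iodine, II
Why: Alkoxide-directed trans-hydroalumination of the propargylic alcohol gives a five-membered vinylalanate with aluminium on C3, and iodinolysis with retention affords the Z iodide.

Step 7
Reactants: 8 (5S,6R)-5-ethenyl-1,5,6-trimethylcyclohex-1-ene; 11 (Z)-3-iodobut-2-en-1-ol
Product: 13 (2Z)-3-methyl-5-[(1S,2S)-1,2,3-trimethylcyclohex-3-en-1-yl]pent-2-en-1-ol, via B-alkyl-9-borabicyclononane 12 (not isolated)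
Conditions: 9-BBN-H, THF, rt; then 11, Pd(dppf)Cl2 (5 mol%), AsPh3, Cs2CO3, DMF/THF/H2O, rt
Reagents that add atoms: none
Why: Hydroboration with 9-BBN is anti-Markovnikov and selective for the monosubstituted vinyl group over the trisubstituted ring alkene, and the B-alkyl Suzuki–Miyaura coupling then joins Cβ to the future C2 with retention of the Z geometry of the vinyl iodide.

Step 8
Reactants: 13 (2Z)-3-methyl-5-[(1S,2S)-1,2,3-trimethylcyclohex-3-en-1-yl]pent-2-en-1-ol
Product: 14 [(2R,3S)-3-methyl-3-{2-[(1S,2S)-1,2,3-trimethylcyclohex-3-en-1-yl]ethyl}oxiran-2-yl]methanol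
Conditions: Ti(OiPr)4 (10 mol%), D-(−)-diisopropyl tartrate (12 mol%), t-BuOOH, 4 Å MS, CH2Cl2, −20 °C
Reagents that add atoms: tert-butyl hydroperoxide, CC(C)(C)OO
Why: In the Sharpless asymmetric epoxidation titanium binds the allylic hydroxyl, so only the chain alkene is epoxidised and the ring alkene is ignored, and the D-(−)-tartrate delivers oxygen to the face of the Z alcohol that gives the (2R,3S) epoxide, S at the future C2.

Step 9
Reactants: 15 1,2,3-trimethoxybenzene
Product: 16 1,5-dibromo-2,3,4-trimethoxybenzene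
Conditions: NBS (2.1 equiv), MeCN, 0 °C → rt
Reagents that add atoms: N-bromosuccinimide, O=C1CCC(=O)N1Br
Why: In this electrophilic aromatic bromination each bromine enters para to one outer methoxy group and ortho to the other (C4, then C6), leaving the single C–H between the two bromines.

Step 10
Reactants: 16 1,5-dibromo-2,3,4-trimethoxybenzene
Product: 17 4,5,6-trimethoxybenzene-1,3-diol
Conditions: Pd2(dba)3 (2 mol%), t-BuXPhos, KOH, 1,4-dioxane/H2O, 100 °C; then HCl, under argon
Reagents that add atoms: potassium hydroxide, [K+].[OH-]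
Why: Palladium-catalysed hydroxylation of aryl bromides (C–O cross-coupling with hydroxide, bulky biarylphosphine ligand) replaces both bromides, and the air-sensitive electron-rich diol is acidified under argon and used at once.

Step 11
Reactants: 17 4,5,6-trimethoxybenzene-1,3-diol
Product: 18 1,2,3-trimethoxy-4,6-bis(tetrahydro-2H-pyran-2-yloxy)benzene
Conditions: 3,4-dihydro-2H-pyran, PPTS, CH2Cl2, rt
Reagents that add atoms: 3,4-dihydro-2H-pyran, C1=COCCC1
Why: Acid-catalysed addition of the phenols to the enol ether (tetrahydropyranylation) gives a bis-acetal that directs lithiation and can later be removed under conditions mild enough for an epoxide.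

Step 12
Reactants: 14 [(2R,3S)-3-methyl-3-{2-[(1S,2S)-1,2,3-trimethylcyclohex-3-en-1-yl]ethyl}oxiran-2-yl]methanol; 18 1,2,3-trimethoxy-4,6-bis(tetrahydro-2H-pyran-2-yloxy)benzene
Product: 22 2-({(2R,3S)-3-methyl-3-[2-((1S,2S)-1,2,3-trimethylcyclohex-3-en-1-yl)ethyl]oxiran-2-yl}methyl)-4,5,6-trimethoxy-1,3-bis(tetrahydro-2H-pyran-2-yloxy)benzene, via lithium alkoxide 19 (not isolated), via epoxy triflate 20 (not isolated), via aryllithium 21 (not isolated)
Conditions: 14, n-BuLi then Tf2O, Et2O, −78 °C; 18, n-BuLi, THF, 0 °C; combine at −78 → −40 °C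
Reagents that add atoms: none
Why: Directed ortho-metalation at the only ring C–H, flanked by two acetal oxygens, gives the aryllithium, which displaces the primary triflate in an SN2 alkylation at −78 °C far faster than it could attack the trisubstituted epoxide, so both epoxide stereocentres are carried over unchanged.

Step 13
Reactants: 22 2-({(2R,3S)-3-methyl-3-[2-((1S,2S)-1,2,3-trimethylcyclohex-3-en-1-yl)ethyl]oxiran-2-yl}methyl)-4,5,6-trimethoxy-1,3-bis(tetrahydro-2H-pyran-2-yloxy)benzene
Product: 24 (2R,3R)-6,7,8-trimethoxy-2-methyl-2-{2-[(1S,2S)-1,2,3-trimethylcyclohex-3-en-1-yl]ethyl}-3,4-dihydro-2H-chromene-3,5-diol, via free resorcinol epoxide 23 (not isolated)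
Conditions: PPTS, MeOH, 0 °C, argon; then CSA (10 mol%), CH2Cl2, −40 → 0 °C
Reagents that add atoms: none
Why: Acetal methanolysis frees both phenols, and Brønsted-acid-catalysed intramolecular epoxide opening should then proceed 6-endo at the tertiary carbon, which carries the positive charge in the transition state, with backside attack, so the 3S epoxide carbon becomes C2 with R configuration, while either hydroxyl of the symmetric resorcinol gives the same product and the other remains as the C5 phenol.

Step 14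
Reactants: 24 (2R,3R)-6,7,8-trimethoxy-2-methyl-2-{2-[(1S,2S)-1,2,3-trimethylcyclohex-3-en-1-yl]ethyl}-3,4-dihydro-2H-chromene-3,5-diol
Product: 25 (2R,3R)-3-hydroxy-6,7,8-trimethoxy-2-methyl-2-{2-[(1S,2S)-1,2,3-trimethylcyclohex-3-en-1-yl]ethyl}-3,4-dihydro-2H-chromen-5-yl acetate
Conditions: Ac2O (1.1 equiv), K2CO3, acetone, 0 °C → rt
Reagents that add atoms: acetic anhydride, CC(=O)OC(C)=O
Why: In this chemoselective O-acetylation K2CO3 deprotonates only the phenol, whose phenoxide is acylated while the hindered, neutral secondary alcohol at C3 is not.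

Step 15
Reactants: 25 (2R,3R)-3-hydroxy-6,7,8-trimethoxy-2-methyl-2-{2-[(1S,2S)-1,2,3-trimethylcyclohex-3-en-1-yl]ethyl}-3,4-dihydro-2H-chromen-5-yl acetate
Product: 26 (2R)-6,7,8-trimethoxy-2-methyl-2-{2-[(1S,2S)-1,2,3-trimethylcyclohex-3-en-1-yl]ethyl}-2H-chromen-5-yl acetate
Conditions: Ph2S[OC(CF3)2Ph]2 (Martin sulfurane), CH2Cl2, 0 °C → rt, dark
Reagents that add atoms: none
Why: Sulfurane dehydration goes through an alkoxysulfonium ion that undergoes anti E2 elimination, and because C2 is quaternary only a benzylic C4–H can be lost, which places the double bond at C3=C4, while room temperature and darkness avoid the electrocyclic ring opening of the 2H-chromene that would scramble C2.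

Step 16
Reactants: 26 (2R)-6,7,8-trimethoxy-2-methyl-2-{2-[(1S,2S)-1,2,3-trimethylcyclohex-3-en-1-yl]ethyl}-2H-chromen-5-yl acetate
Product: 27 (2R)-6,7,8-trimethoxy-2-methyl-2-{2-[(1S,2S)-1,2,3-trimethylcyclohex-3-en-1-yl]ethyl}-2H-chromen-5-ol
Conditions: K2CO3 (cat.), MeOH, 0 °C → rt, dark
Reagents that add atoms: none
Why: Base-catalysed methanolysis (transesterification) of the aryl acetate releases the C5 phenol under conditions that leave the chromene, both alkenes and C2 untouched.

Compound list
1 | pent-1-en-3-one | CCC(=O)C=C | starting material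
2 | (Z)-3-(triisopropylsilyloxy)penta-1,3-diene | C=C/C(O[Si](C(C)C)(C(C)C)C(C)C)=C/C | intermediate
3 | (E)-2-methylbut-2-enal | C/C=C(\C)C=O | starting material
4 | (1R,2R)-1,2,3-trimethyl-4-(triisopropylsilyloxy)cyclohex-4-ene-1-carbaldehyde (C3 epimers) | O=C[C@]1(C)CC=C(O[Si](C(C)C)(C(C)C)C(C)C)C(C)[C@H]1C | intermediate
5 | {[(4S,5R)-4-ethenyl-4,5,6-trimethylcyclohex-1-en-1-yl]oxy}triisopropylsilane (C6 epimers) | C=C[C@]1(C)CC=C(O[Si](C(C)C)(C(C)C)C(C)C)C(C)[C@H]1C | intermediate (not isolated)
6 | (3R,4S)-4-ethenyl-2,3,4-trimethylcyclohexan-1-one (C2 epimers) | C=C[C@]1(C)CCC(=O)C(C)[C@H]1C | intermediate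
7 | (3S,4S)-4-ethenyl-2,3,4-trimethylcyclohex-1-en-1-yl trifluoromethanesulfonate | C=C[C@]1(C)CCC(OS(=O)(=O)C(F)(F)F)=C(C)[C@H]1C | intermediate
8 | (5S,6R)-5-ethenyl-1,5,6-trimethylcyclohex-1-ene | C=C[C@]1(C)CCC=C(C)[C@H]1C | intermediate
9 | but-2-yn-1-ol | CC#CCO | starting material
10 | sodium 2,2-bis(2-methoxyethoxy)-3-methyl-2,5-dihydro-1,2-oxaaluminol-2-uide (cyclic vinylalanate) | [Na+].CC1=CCO[Al-]1(OCCOC)OCCOC | intermediate (not isolated)
11 | (Z)-3-iodobut-2-en-1-ol | OC/C=C(/C)I | intermediate
12 | 9-{2-[(1R,2S)-1,2,3-trimethylcyclohex-3-en-1-yl]ethyl}-9-borabicyclo[3.3.1]nonane | C1CC2CCCC(C1)B2CC[C@]1(C)CCC=C(C)[C@H]1C | intermediate (not isolated)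
13 | (2Z)-3-methyl-5-[(1S,2S)-1,2,3-trimethylcyclohex-3-en-1-yl]pent-2-en-1-ol | OC/C=C(/C)CC[C@]1(C)CCC=C(C)[C@H]1C | intermediate
14 | [(2R,3S)-3-methyl-3-{2-[(1S,2S)-1,2,3-trimethylcyclohex-3-en-1-yl]ethyl}oxiran-2-yl]methanol | OC[C@H]1O[C@@]1(C)CC[C@]2(C)CCC=C(C)[C@H]2C | intermediate
15 | 1,2,3-trimethoxybenzene | COc1cccc(OC)c1OC | starting material
16 | 1,5-dibromo-2,3,4-trimethoxybenzene | COc1c(OC)c(Br)cc(Br)c1OC | intermediate
17 | 4,5,6-trimethoxybenzene-1,3-diol | COc1c(OC)c(O)cc(O)c1OC | intermediate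
18 | 1,2,3-trimethoxy-4,6-bis(tetrahydro-2H-pyran-2-yloxy)benzene (acetal carbons unassigned) | COc1c(OC)c(OC2CCCCO2)cc(OC2CCCCO2)c1OC | intermediate
19 | lithium [(2R,3S)-3-methyl-3-{2-[(1S,2S)-1,2,3-trimethylcyclohex-3-en-1-yl]ethyl}oxiran-2-yl]methanolate | [Li+].[O-]C[C@H]1O[C@@]1(C)CC[C@]2(C)CCC=C(C)[C@H]2C | intermediate (not isolated)
20 | [(2R,3S)-3-methyl-3-{2-[(1S,2S)-1,2,3-trimethylcyclohex-3-en-1-yl]ethyl}oxiran-2-yl]methyl trifluoromethanesulfonate | FC(F)(F)S(=O)(=O)OC[C@H]1O[C@@]1(C)CC[C@]2(C)CCC=C(C)[C@H]2C | intermediate (not isolated)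
21 | [3,4,5-trimethoxy-2,6-bis(tetrahydro-2H-pyran-2-yloxy)phenyl]lithium | [Li]c1c(OC2CCCCO2)c(OC)c(OC)c(OC)c1OC1CCCCO1 | intermediate (not isolated)
22 | 2-({(2R,3S)-3-methyl-3-[2-((1S,2S)-1,2,3-trimethylcyclohex-3-en-1-yl)ethyl]oxiran-2-yl}methyl)-4,5,6-trimethoxy-1,3-bis(tetrahydro-2H-pyran-2-yloxy)benzene | COc1c(OC)c(OC2CCCCO2)c(C[C@H]3O[C@@]3(C)CC[C@]4(C)CCC=C(C)[C@H]4C)c(OC2CCCCO2)c1OC | intermediate
23 | 2-({(2R,3S)-3-methyl-3-[2-((1S,2S)-1,2,3-trimethylcyclohex-3-en-1-yl)ethyl]oxiran-2-yl}methyl)-4,5,6-trimethoxybenzene-1,3-diol | COc1c(OC)c(O)c(C[C@H]2O[C@@]2(C)CC[C@]3(C)CCC=C(C)[C@H]3C)c(O)c1OC | intermediate (not isolated)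
24 | (2R,3R)-6,7,8-trimethoxy-2-methyl-2-{2-[(1S,2S)-1,2,3-trimethylcyclohex-3-en-1-yl]ethyl}-3,4-dihydro-2H-chromene-3,5-diol | COc1c(O)c2c(c(OC)c1OC)O[C@](C)(CC[C@]1(C)CCC=C(C)[C@H]1C)[C@H](O)C2 | intermediate
25 | (2R,3R)-3-hydroxy-6,7,8-trimethoxy-2-methyl-2-{2-[(1S,2S)-1,2,3-trimethylcyclohex-3-en-1-yl]ethyl}-3,4-dihydro-2H-chromen-5-yl acetate | COc1c(OC(C)=O)c2c(c(OC)c1OC)O[C@](C)(CC[C@]1(C)CCC=C(C)[C@H]1C)[C@H](O)C2 | intermediate
26 | (2R)-6,7,8-trimethoxy-2-methyl-2-{2-[(1S,2S)-1,2,3-trimethylcyclohex-3-en-1-yl]ethyl}-2H-chromen-5-yl acetate | COc1c(OC(C)=O)c2c(c(OC)c1OC)O[C@](C)(CC[C@]1(C)CCC=C(C)[C@H]1C)C=C2 | intermediate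
27 | (2R)-6,7,8-trimethoxy-2-methyl-2-{2-[(1S,2S)-1,2,3-trimethylcyclohex-3-en-1-yl]ethyl}-2H-chromen-5-ol | COc1c(O)c2c(c(OC)c1OC)O[C@](C)(CC[C@]1(C)CCC=C(C)[C@H]1C)C=C2 | target

Total step count: 16. Longest linear sequence: 12 steps (steps 1–5, 7, 8, 12–16, from pent-1-en-3-one).

Steps most likely to fail

Step 2. The bond between the two methyl-bearing carbons forms slowly, so catalyst decay, loss of the silyl group from the diene and an uncatalysed background pathway may erode conversion and enantiomeric purity. The fallback sets out from 2 and 3 and returns at 7; it gives up catalyst control and resolves. Me2AlCl in CH2Cl2 at −78 °C promotes the same cycloaddition without asymmetric induction to give racemic adduct F1. The methylenation and hydrolysis of step 3 then lead through racemic vinyl silyl enol ether F2 to racemic vinyl ketone F3. The triflation of step 4 gives racemic enol triflate F4, a single constitutional isomer without epimeric centres. This is separated by preparative chromatography on a chiral stationary phase, and its (3S,4S) enantiomer is 7.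

Step 13. Attack of the phenol at the secondary epoxide carbon (5-exo closure to a dihydrobenzofuran) may compete, or ionisation at the tertiary carbon may loosen the inversion and erode C2. The fallback sets out from 13 and 17 and returns at 27; it forms O1–C2 by asymmetric allylic etherification and closes the pyran ring by olefin metathesis, with no epoxide. ClCO2Me and pyridine convert 13 into methyl carbonate F7. Vilsmeier–Haack formylation (POCl3, DMF) of 17 at its only free ring position gives 2,6-dihydroxy-3,4,5-trimethoxybenzaldehyde F8. Pd2(dba)3 is used with the enantiomer of N,N′-(cyclohexane-1,2-diyl)bis[2-(diphenylphosphanyl)benzamide] that delivers the 3R product. It joins one phenolic oxygen of F8 to the more substituted allyl terminus of F7 and gives tertiary aryl ether F9. Ph3P=CH2 turns the formyl group into a vinyl group in diene F10. Second-generation Grubbs catalyst (CH2Cl2, 40 °C, dark) then closes C3=C4 to give 27.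

Step 4. Proton loss toward C5′ instead of C3′ would leak material into the less substituted enol triflate and end as a misplaced ring alkene. The fallback sets out from 6 and returns at 7; it makes the regiochemistry an isolable matter. Isopropenyl acetate with catalytic TsOH at reflux equilibrates 6 to the more substituted enol acetate F5, which can be separated from its regioisomer. MeLi (2 equiv, THF, 0 °C) cleaves it to the regiodefined lithium enolate F6, which PhNTf2 traps as 7.

Further compounds
F1 | step 2 | racemic 1,2-cis-1,2,3-trimethyl-4-(triisopropylsilyloxy)cyclohex-4-ene-1-carbaldehyde (both enantiomers) | O=C[C@]1(C)CC=C(O[Si](C(C)C)(C(C)C)C(C)C)C(C)[C@H]1C.O=C[C@@]1(C)CC=C(O[Si](C(C)C)(C(C)C)C(C)C)C(C)[C@@H]1C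
F2 | step 2 | racemic {[4-ethenyl-4,5,6-trimethylcyclohex-1-en-1-yl]oxy}triisopropylsilane (both enantiomers, not isolated) | C=C[C@]1(C)CC=C(O[Si](C(C)C)(C(C)C)C(C)C)C(C)[C@H]1C.C=C[C@@]1(C)CC=C(O[Si](C(C)C)(C(C)C)C(C)C)C(C)[C@@H]1C
F3 | step 2 | racemic 4-ethenyl-2,3,4-trimethylcyclohexan-1-one (both enantiomers) | C=C[C@]1(C)CCC(=O)C(C)[C@H]1C.C=C[C@@]1(C)CCC(=O)C(C)[C@@H]1C
F4 | step 2 | racemic 4-ethenyl-2,3,4-trimethylcyclohex-1-en-1-yl trifluoromethanesulfonate (both enantiomers) | C=C[C@]1(C)CCC(OS(=O)(=O)C(F)(F)F)=C(C)[C@H]1C.C=C[C@@]1(C)CCC(OS(=O)(=O)C(F)(F)F)=C(C)[C@@H]1C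
F5 | step 4 | (3S,4S)-4-ethenyl-2,3,4-trimethylcyclohex-1-en-1-yl acetate | C=C[C@]1(C)CCC(OC(C)=O)=C(C)[C@H]1C
F6 | step 4 | lithium (3S,4S)-4-ethenyl-2,3,4-trimethylcyclohex-1-en-1-olate | [Li+].C=C[C@]1(C)CCC([O-])=C(C)[C@H]1C
F7 | step 13 | methyl (2Z)-3-methyl-5-[(1S,2S)-1,2,3-trimethylcyclohex-3-en-1-yl]pent-2-en-1-yl carbonate | COC(=O)OC/C=C(/C)CC[C@]1(C)CCC=C(C)[C@H]1C
F8 | step 13 | 2,6-dihydroxy-3,4,5-trimethoxybenzaldehyde | COc1c(OC)c(O)c(C=O)c(O)c1OC
F9 | step 13 | 2-hydroxy-3,4,5-trimethoxy-6-({(3R)-3-methyl-5-[(1S,2S)-1,2,3-trimethylcyclohex-3-en-1-yl]pent-1-en-3-yl}oxy)benzaldehyde | COc1c(OC)c(O)c(C=O)c(O[C@@](C)(C=C)CC[C@]2(C)CCC=C(C)[C@H]2C)c1OC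
F10 | step 13 | 2-ethenyl-4,5,6-trimethoxy-3-({(3R)-3-methyl-5-[(1S,2S)-1,2,3-trimethylcyclohex-3-en-1-yl]pent-1-en-3-yl}oxy)phenol | COc1c(OC)c(O)c(C=C)c(O[C@@](C)(C=C)CC[C@]2(C)CCC=C(C)[C@H]2C)c1OC
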